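The numbering used is the carbocycle C1–C10 (methyls on C4 and C10, ether O bridging C5/C10, lactone O on C8, ester O on C9, lactone carbons C11–C13). One annulation closes both oxepanes and the carbocycle by making O–C10 and C8–C9 together. It exploits the 1,4-relation of the C5 oxygen and C8 (a γ-lactol) and the vicinal O–C10/C9–C8 pattern of the oxepane made of O and C5–C10. The precursor has only a temporary lactol ring, tethered through C4–C1 to an alkenyl diphenylsulfonium (C9=C10). Base sends the C5 alkoxide to C10; the C9 ylide attacks the C8 aldehyde and closes to the 8,9-epoxide, whose oxygen later carries the isovalerate.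

Key step: step 9

Assumption: the (S)-configured phosphoric acid of step 1 is taken to deliver the crotyl group to the Si face of the aldehyde (C5 = R); should the sense be the reverse, its enantiomer is used.

Step 1
Reactants: 1 methyl 4-oxobutanoate; 2 (E)-crotylboronic acid pinacol ester
Product: 4 (5R)-5-[(2S)-but-3-en-2-yl]oxolan-2-one, via hydroxy ester 3 (not isolated)
Conditions: (S)-3,3'-bis(2,4,6-triisopropylphenyl)-1,1'-binaphthyl-2,2'-diyl hydrogen phosphate (5 mol %), toluene, −30 °C; then H2O, p-TsOH·H2O (10 mol %), rt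
Reagents that add atoms: none
Why: Brønsted-acid-catalysed crotylboration runs through a closed chair transition state in which the (E)-crotyl geometry sets the anti C4/C5 relationship and the chiral phosphate the absolute sense, and the γ-hydroxy ester then lactonises under acid.

Step 2
Reactants: 5 pent-1-en-4-yne
Product: 7 (1E)-1-iodo-2-methylpenta-1,4-diene, via alkenylalane 6 (not isolated)
Conditions: AlMe3 (2 equiv), Cp2ZrCl2 (25 mol %), CH2Cl2, 0 °C → rt; then I2, THF, −30 → 0 °C
Reagents that add atoms: trimethylaluminium C[Al](C)C; iodine [I][I]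
Why: Negishi carboalumination adds methyl and aluminium syn across the terminal alkyne while leaving the isolated alkene alone, and iodinolysis with retention gives the (E)-iodide.

Step 3
Reactants: 4 lactone; 7 iodo diene (3 equiv)
Product: 8 (5R)-5-[(2S,3E,6E)-7-iodo-6-methylhepta-3,6-dien-2-yl]oxolan-2-one (3E drawn; the 3Z isomer is equally usable)
Conditions: second-generation Hoveyda–Grubbs catalyst (5 mol %), CH2Cl2, 40 °C
Reagents that add atoms: none
Why: Olefin cross-metathesis joins the two monosubstituted alkenes with loss of ethene while the trisubstituted iodoalkene is inert to the ruthenium carbene, and the geometry of the new C2=C3 bond does not matter because it is reduced next.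

Step 4
Reactants: 8 diene lactone
Product: 9 (5R)-5-[(2S,6E)-7-iodo-6-methylhept-6-en-2-yl]oxolan-2-one
Conditions: TsNHNH2 (5 equiv), NaOAc (6 equiv), DME/H2O, 85 °C
Reagents that add atoms: none
Why: Diimide reduction transfers hydrogen in a concerted syn fashion to the disubstituted C2=C3 alkene much faster than to the trisubstituted iodoalkene and does not cleave the C–I bond.

Step 5
Reactants: 9 iodo lactone
Product: 10 (5R)-5-[(2S,6E)-6-methyl-7-(phenylsulfanyl)hept-6-en-2-yl]oxolan-2-one
Conditions: PhSH (1.2 equiv), Pd2(dba)3 (2.5 mol %), Xantphos (5 mol %), iPr2NEt (2 equiv), 1,4-dioxane, 100 °C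
Reagents that add atoms: thiophenol Sc1ccccc1
Why: Palladium-catalysed C–S cross-coupling (oxidative addition to zerovalent palladium, thiolate exchange, reductive elimination) replaces iodide by phenylthio with retention of alkene geometry under an amine base that the lactone tolerates.

Step 6
Reactants: 10 sulfide lactone
Product: 11 tert-butyl 2-[(3R,5R)-5-[(2S,6E)-6-methyl-7-(phenylsulfanyl)hept-6-en-2-yl]-2-oxooxolan-3-yl]acetate
Conditions: LDA (1.1 equiv), THF, −78 °C; then BrCH2CO2tBu (1.3 equiv), DMPU, −78 → −40 °C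
Reagents that add atoms: tert-butyl bromoacetate CC(C)(C)OC(=O)CBr
Why: Enolate alkylation (SN2) of the γ-lactone lithium enolate should occur on the face anti to the branched C5 substituent, which sets C7 as the 3,5-trans (3R,5R) isomer.

Step 7
Reactants: 11 lactone ester
Product: 12 tert-butyl 2-[(3R,5R)-2-hydroxy-5-[(2S,6E)-6-methyl-7-(phenylsulfanyl)hept-6-en-2-yl]oxolan-3-yl]acetate (lactol; both anomers)
Conditions: DIBAL-H (1.1 equiv), CH2Cl2, −78 °C; aq. Rochelle salt
Reagents that add atoms: none
Why: Partial hydride reduction with DIBAL-H at −78 °C stops at the tetrahedral aluminium hemiacetal of the lactone and should leave the tert-butyl ester and the alkenyl sulfide untouched.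

Step 8
Reactants: 12 lactol sulfide
Product: 13 [(1E,6S)-6-[(2R,4R)-4-(2-tert-butoxy-2-oxoethyl)-5-hydroxyoxolan-2-yl]-2-methylhept-1-en-1-yl]diphenylsulfonium trifluoromethanesulfonate
Conditions: Ph2I+ TfO− (1.2 equiv), Cu(OAc)2 (5 mol %), ClCH2CH2Cl, 80 °C
Reagents that add atoms: diphenyliodonium trifluoromethanesulfonate [O-]S(=O)(=O)C(F)(F)F.c1ccc(cc1)[I+]c1ccccc1
Why: Copper-catalysed S-arylation (aryl transfer from the diaryliodonium salt through an aryl copper intermediate) turns the sulfide into the alkenyl diphenylsulfonium salt under neutral conditions that the lactol and the ester should survive.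

Step 9
Reactants: 13 lactol alkenylsulfonium triflate
Product: 15 tert-butyl 2-[(4S,5R,7R,8S,9S,10R)-5,10:8,9-diepoxy-4,10-dimethylcyclodecan-7-yl]acetate (locants of the C1–C10 numbering above), via oxepane sulfonium ylide 14 (not isolated)
Conditions: DBU (2 equiv), CH2Cl2 (0.005 M), 0 °C → rt
Reagents that add atoms: none
Why: Proposed new method: DBU opens the lactol to the γ-hydroxy aldehyde and the C5 alkoxide adds 7-exo-trig to C10 of the tethered alkenylsulfonium (O–C10 bond, oxepane B with C1–C4), giving ylide 14, whose carbanion at C9 attacks the C8 aldehyde 7-exo-trig (C8–C9 bond, oxepane A with C6–C9) before the anti betaine closes 3-exo-tet with loss of diphenyl sulfide to the 8,9-epoxide. The closest known reaction type is the epoxy-annulation of β- or γ-heteroatom-substituted carbonyl compounds with vinylsulfonium salts (conjugate addition followed by Corey–Chaykovsky epoxidation), which has not been run with a tethered β,β-disubstituted alkenylsulfonium. C10 is not an independent stereocentre because the ether can bridge C5 and C10 only in the cis sense, and since the conjugate addition is reversible (retro-Michael from the ylide) only the adduct able to bridge should go on. The epoxide must be cis-fused to oxepane A and forms from a trans-diaxial alkoxide/sulfonium betaine, in which the bulky Ph2S+ group at C9 should sit anti to the C10 methyl group, so that the epoxide oxygen ends on the methyl face (8S,9S), cis to the C7 side chain fixed in step 6. The step needs O5 to react in preference to the anomeric hydroxyl and to a second molecule, which the seven-membered intramolecular addition, the non-nucleophilic base and high dilution should secure, and C7 epimerisation is limited because the aldehyde stays masked as the lactol until O5 has reacted.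

Step 10
Reactants: 15 epoxy ester
Product: 16 (4S,5R,7R,8R,9S,10R)-5,10-epoxy-9-hydroxy-13-norgermacran-12,8-olide (γ-lactone C12(=O)–O–C8 with C11 = CH2 and free 9-OH)
Conditions: (+)-camphor-10-sulfonic acid (20 mol %), CH2Cl2, 0 °C → rt
Reagents that add atoms: none
Why: Acid-catalysed epoxide-opening lactonisation lets the tert-butyl ester carbonyl oxygen attack C8 5-exo with inversion and lose 2-methylpropene, which should give the trans-fused γ-lactone and leave the C9 hydroxyl with the configuration set in step 9.

Step 11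
Reactants: 16 hydroxy lactone
Product: 17 (4S,5R,7R,8R,9S,10R)-5,10-epoxy-9-(3-methylbutanoyloxy)-13-norgermacran-12,8-olide
Conditions: (iBuCO)2O (2 equiv), DMAP (0.2 equiv), Et3N (3 equiv), CH2Cl2, rt
Reagents that add atoms: 3-methylbutanoic anhydride CC(C)CC(=O)OC(=O)CC(C)C
Why: DMAP-catalysed acylation (nucleophilic catalysis through the acylpyridinium ion) esterifies the only free hydroxyl, the hindered secondary C9–OH, without touching a stereocentre.

Step 12
Reactants: 17 isovalerate lactone
Product: 20 target CNP0274454.1, via Mannich base 18 (not isolated), via ammonium iodide 19 (not isolated)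
Conditions: LiHMDS (1.1 equiv), THF, −78 °C; Me2N+=CH2 I− (1.5 equiv), −78 °C → rt; then MeI (10 equiv), MeOH, rt; then aq. NaHCO3, CH2Cl2, rt
Reagents that add atoms: Eschenmoser's salt (N,N-dimethylmethyleneiminium iodide) C=[N+](C)C.[I-]; iodomethane CI (its methyl group stays only in intermediate 19)
Why: Because γ-lactone α-protons are several pKa units more acidic than those of the acyclic isovalerate, LiHMDS should form the lactone enolate selectively, and its Mannich reaction with Eschenmoser's salt followed by N-methylation and E1cB elimination (α-methylenation) installs the C11=C13 alkene and removes the transient C11 stereocentre.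

Compound list
1 | methyl 4-oxobutanoate | COC(=O)CCC=O | starting material
2 | (E)-crotylboronic acid pinacol ester | C/C=C/CB1OC(C)(C)C(C)(C)O1 | starting material
3 | methyl (4R,5S)-4-hydroxy-5-methylhept-6-enoate | COC(=O)CC[C@@H](O)[C@@H](C)C=C | intermediate (not isolated)
4 | (5R)-5-[(2S)-but-3-en-2-yl]oxolan-2-one | O=C1CC[C@@H](O1)[C@@H](C)C=C | intermediate
5 | pent-1-en-4-yne | C=CCC#C | starting material
6 | dimethyl[(1E)-2-methylpenta-1,4-dien-1-yl]alumane | C=CC/C(C)=C/[Al](C)C | intermediate (not isolated)
7 | (1E)-1-iodo-2-methylpenta-1,4-diene | C=CC/C(C)=C/I | intermediate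
8 | (5R)-5-[(2S,3E,6E)-7-iodo-6-methylhepta-3,6-dien-2-yl]oxolan-2-one | O=C1CC[C@@H](O1)[C@@H](C)/C=C/C/C(C)=C/I | intermediate
9 | (5R)-5-[(2S,6E)-7-iodo-6-methylhept-6-en-2-yl]oxolan-2-one | O=C1CC[C@@H](O1)[C@@H](C)CCC/C(C)=C/I | intermediate
10 | (5R)-5-[(2S,6E)-6-methyl-7-(phenylsulfanyl)hept-6-en-2-yl]oxolan-2-one | O=C1CC[C@@H](O1)[C@@H](C)CCC/C(C)=C/Sc1ccccc1 | intermediate
11 | tert-butyl 2-[(3R,5R)-5-[(2S,6E)-6-methyl-7-(phenylsulfanyl)hept-6-en-2-yl]-2-oxooxolan-3-yl]acetate | O=C1O[C@@H]([C@@H](C)CCC/C(C)=C/Sc2ccccc2)C[C@@H]1CC(=O)OC(C)(C)C | intermediate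
12 | tert-butyl 2-[(3R,5R)-2-hydroxy-5-[(2S,6E)-6-methyl-7-(phenylsulfanyl)hept-6-en-2-yl]oxolan-3-yl]acetate (anomer mixture) | OC1O[C@@H]([C@@H](C)CCC/C(C)=C/Sc2ccccc2)C[C@@H]1CC(=O)OC(C)(C)C | intermediate
13 | [(1E,6S)-6-[(2R,4R)-4-(2-tert-butoxy-2-oxoethyl)-5-hydroxyoxolan-2-yl]-2-methylhept-1-en-1-yl]diphenylsulfonium trifluoromethanesulfonate (anomer mixture) | OC1O[C@@H]([C@@H](C)CCC/C(C)=C/[S+](c2ccccc2)c2ccccc2)C[C@@H]1CC(=O)OC(C)(C)C.[O-]S(=O)(=O)C(F)(F)F | intermediate
14 | tert-butyl (3R)-3-formyl-4-[(2R,3S,7R)-7-[(diphenylsulfonio)methanidyl]-3,7-dimethyloxepan-2-yl]butanoate (sulfonium ylide) | O=C[C@@H](CC(=O)OC(C)(C)C)C[C@H]1O[C@](C)(CCC[C@@H]1C)[CH-][S+](c1ccccc1)c1ccccc1 | intermediate (not isolated)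
15 | tert-butyl 2-[(4S,5R,7R,8S,9S,10R)-5,10:8,9-diepoxy-4,10-dimethylcyclodecan-7-yl]acetate | CC(C)(C)OC(=O)C[C@H]1C[C@H]2O[C@](C)(CCC[C@@H]2C)[C@H]3O[C@@H]13 | intermediate
16 | (4S,5R,7R,8R,9S,10R)-5,10-epoxy-9-hydroxy-13-norgermacran-12,8-olide | O=C1O[C@@H]2[C@@H](C1)C[C@H]1O[C@](C)(CCC[C@@H]1C)[C@H]2O | intermediate
17 | (4S,5R,7R,8R,9S,10R)-5,10-epoxy-9-(3-methylbutanoyloxy)-13-norgermacran-12,8-olide | O=C1O[C@@H]2[C@@H](C1)C[C@H]1O[C@](C)(CCC[C@@H]1C)[C@H]2OC(=O)CC(C)C | intermediate
18 | 11-(dimethylaminomethyl) derivative of 17 (C11 epimers) | O=C1O[C@@H]2[C@@H](C1CN(C)C)C[C@H]1O[C@](C)(CCC[C@@H]1C)[C@H]2OC(=O)CC(C)C | intermediate (not isolated)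
19 | 11-(trimethylammoniomethyl) derivative of 17, iodide (C11 epimers) | O=C1O[C@@H]2[C@@H](C1C[N+](C)(C)C)C[C@H]1O[C@](C)(CCC[C@@H]1C)[C@H]2OC(=O)CC(C)C.[I-] | intermediate (not isolated)
20 | CNP0274454.1, (4S,5R,7R,8R,9S,10R)-5,10-epoxy-9-(3-methylbutanoyloxy)germacr-11(13)-en-12,8-olide | C=C1C(=O)O[C@@H]2[C@@H]1C[C@H]1O[C@](C)(CCC[C@@H]1C)[C@H]2OC(=O)CC(C)C | target

Total step count: 12. Longest linear sequence: 11 steps (steps 1 and 3–12, from methyl 4-oxobutanoate); step 2 is a one-step side branch.

Steps most likely to fail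

1. Step 9 (Proposed new method). The hindered conjugate addition to the β,β-disubstituted alkenylsulfonium may be too slow, so that intermolecular addition, γ-deprotonation of the sulfonium or closure of the epoxide on the wrong face takes over. The fallback uses known chemistry, sets out from iodide 9 and comes back at hydroxy lactone 16. Alkylation of 9 with tert-butyl bromoacetate as in step 6 gives iodo lactone F1, and DIBAL-H reduction as in step 7 gives iodo lactol F2. An intramolecular Nozaki–Hiyama–Kishi reaction (CrCl2, NiCl2 cat., DMSO, high dilution) then closes the ten-membered ring at C8–C9 to give cyclodecene diol F3, whose C8 configuration depends on the macrocyclisation. Hydroxyl-directed, A(1,3)-controlled epoxidation (mCPBA, NaHCO3, CH2Cl2) should give threo epoxy diol F4. Camphorsulfonic acid then induces transannular anti opening of the epoxide at C10 by the C5 hydroxyl and lactonisation of the C8 hydroxyl, arriving at 16. In this variant the ether bond and the C8–C9 bond are made in separate steps.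

2. Step 8. Arylation at carbon of the electron-rich alkenyl sulfide, or copper- and heat-induced degradation of the lactol, may compete with aryl transfer to sulfur. The fallback sets out from lactol 12 and comes back at epoxide 15. S-Alkylation with methyl triflate (2,6-di-tert-butylpyridine, CH2Cl2, 0 °C) gives methylphenylsulfonium salt F5, which is put through the DBU cascade of step 9 with methyl phenyl sulfide as the leaving group.

3. Step 12. Competing enolisation of the isovalerate, or acyl transfer from the enolate, may erode the methylenation. The fallback sets out from hydroxy lactone 16 and comes back at target 20. Carboxylation of the lactone α-position with methoxymagnesium methyl carbonate (CH3OMgOCO2CH3, DMF, 130 °C) gives carboxylic acid F6. Decarboxylative Mannich methylenation (aq. HCHO, Et2NH, NaOAc, AcOH) gives methylene hydroxy lactone F7, and acylation with 3-methylbutanoic anhydride and DMAP as in step 11 gives 20.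

Further compounds
F1 | step 9 | tert-butyl 2-[(3R,5R)-5-[(2S,6E)-7-iodo-6-methylhept-6-en-2-yl]-2-oxooxolan-3-yl]acetate | O=C1O[C@@H]([C@@H](C)CCC/C(C)=C/I)C[C@@H]1CC(=O)OC(C)(C)C
F2 | step 9 | tert-butyl 2-[(3R,5R)-2-hydroxy-5-[(2S,6E)-7-iodo-6-methylhept-6-en-2-yl]oxolan-3-yl]acetate (anomer mixture) | OC1O[C@@H]([C@@H](C)CCC/C(C)=C/I)C[C@@H]1CC(=O)OC(C)(C)C
F3 | step 9 | tert-butyl 2-[(4S,5R,7R,8R,9E)-5,8-dihydroxy-4,10-dimethylcyclodec-9-en-7-yl]acetate | CC(C)(C)OC(=O)C[C@H]1C[C@@H](O)[C@@H](C)CCC/C(C)=C/[C@@H]1O
F4 | step 9 | tert-butyl 2-[(4S,5R,7R,8R,9S,10S)-9,10-epoxy-5,8-dihydroxy-4,10-dimethylcyclodecan-7-yl]acetate | CC(C)(C)OC(=O)C[C@H]1C[C@@H](O)[C@@H](C)CCC[C@]2(C)O[C@H]2[C@@H]1O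
F5 | step 8 | [(1E,6S)-6-[(2R,4R)-4-(2-tert-butoxy-2-oxoethyl)-5-hydroxyoxolan-2-yl]-2-methylhept-1-en-1-yl](methyl)phenylsulfonium trifluoromethanesulfonate | OC1O[C@@H]([C@@H](C)CCC/C(C)=C/[S+](C)c2ccccc2)C[C@@H]1CC(=O)OC(C)(C)C.[O-]S(=O)(=O)C(F)(F)F
F6 | step 12 | (4S,5R,7R,8R,9S,10R)-5,10-epoxy-9-hydroxy-12-oxo-13-norgermacran-12,8-olide-11-carboxylic acid (C11 epimers) | O=C1O[C@@H]2[C@@H](C1C(O)=O)C[C@H]1O[C@](C)(CCC[C@@H]1C)[C@H]2O
F7 | step 12 | (4S,5R,7R,8R,9S,10R)-5,10-epoxy-9-hydroxygermacr-11(13)-en-12,8-olide | C=C1C(=O)O[C@@H]2[C@@H]1C[C@H]1O[C@](C)(CCC[C@@H]1C)[C@H]2O
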